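**Plan**

- Retrosynthesis: the three benzyl ethers come off last. The C3 configuration is traced to a reduction/re-oxidation pair on the racemic ketone. Ring C is then cut at C2–C3 and C4–C4a together, giving an aryloxymethyl cation (ring A + O1 + C2) and a ketene dithioacetal (C3 + masked C4 + ring B). The C5'–C(CH3)2 bond of ring B goes back to a 4'-O-prenyl ether.
- Enabling feature: C2 is a formaldehyde-level carbon on O1, so C2=O1(+)–C8a=C4a is a 2-oxonia-diene. Its terminus C4a is ortho to O1 and para to the 7-oxygen of ring A. C3–C4 is a two-carbon unit at the arylacetic acid (ketene) oxidation level.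
- Forward: the ring B aldehyde is made by O-prenylation, benzylation, aromatic Claisen rearrangement and methylation, then homologated to the ketene dithioacetal. Ring A is made into its acetoxymethyl ether. A cationic (4+2) annulation closes ring C as the C4 spiro-dithiane, and hydrolysis gives the racemic isoflavanone.
- Stereochemistry: C3 is formed racemic on purpose. It is set by catalyst-controlled asymmetric transfer hydrogenation with dynamic kinetic resolution ((S,S)-TsDPEN ligand), then kept through re-oxidation and a non-basic debenzylation.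

Key step: step 7

Remark on the chemistry: the target is (3S). C3–H is benzylic and alpha to the ketone, so it is fixed late and only non-basic steps follow it.

**Route**

Step 1
Reactants: 1 2,3,4-trihydroxybenzaldehyde; 2 1-bromo-3-methylbut-2-ene (prenyl bromide)
Product: 3 2,3-dihydroxy-4-[(3-methylbut-2-en-1-yl)oxy]benzaldehyde
Conditions: NaHCO3, NaI (cat.), DMF, 40 °C
Reagents that add atoms: none
Why: Regioselective Williamson etherification, because the 4-OH (para to the formyl group and not hydrogen-bonded to it) is the most acidic phenol and is the only one alkylated by a weak base.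

Step 2
Reactants: 3 2,3-dihydroxy-4-[(3-methylbut-2-en-1-yl)oxy]benzaldehyde
Product: 4 2,3-bis(benzyloxy)-4-[(3-methylbut-2-en-1-yl)oxy]benzaldehyde
Conditions: BnBr, K2CO3, DMF, 60 °C
Reagents that add atoms: benzyl bromide, BrCc1ccccc1
Why: Williamson etherification of the two remaining phenols; benzyl ethers tolerate the later heat, organolithium and Lewis acid.

Step 3
Reactants: 4 2,3-bis(benzyloxy)-4-[(3-methylbut-2-en-1-yl)oxy]benzaldehyde
Product: 5 2,3-bis(benzyloxy)-4-hydroxy-5-(2-methylbut-3-en-2-yl)benzaldehyde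
Conditions: PhNEt2, 180 °C, sealed tube
Reagents that add atoms: none
Why: Aromatic Claisen rearrangement, in which the [3,3] shift delivers the allyl unit with inversion (giving the 1,1-dimethylallyl group) to C5, the only free ortho carbon, and tautomerisation restores the phenol.

Step 4
Reactants: 5 2,3-bis(benzyloxy)-4-hydroxy-5-(2-methylbut-3-en-2-yl)benzaldehyde
Product: 6 2,3-bis(benzyloxy)-4-methoxy-5-(2-methylbut-3-en-2-yl)benzaldehyde
Conditions: MeI, K2CO3, DMF, rt
Reagents that add atoms: iodomethane, CI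
Why: Williamson methylation of an acidic (para-formyl) phenoxide by a small electrophile, which should overcome the flanking substituents.

Step 5
Reactants: 6 2,3-bis(benzyloxy)-4-methoxy-5-(2-methylbut-3-en-2-yl)benzaldehyde; 7 2-(trimethylsilyl)-1,3-dithiane
Product: 9 2-{[2,3-bis(benzyloxy)-4-methoxy-5-(2-methylbut-3-en-2-yl)phenyl]methylidene}-1,3-dithiane, via lithiated dithiane 8 (not isolated)
Conditions: n-BuLi, THF, −78 → 0 °C (7 → 8); then 6, −78 °C → rt
Reagents that add atoms: none
Why: Peterson olefination, in which the silyl-stabilised dithiane anion adds to the aldehyde and the beta-silyl alkoxide eliminates Me3SiOLi to give the ketene dithioacetal, a ketene surrogate that already carries C3 and C4.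

Step 6
Reactants: 10 3-(benzyloxy)phenol; 11 bromomethyl acetate
Product: 12 [3-(benzyloxy)phenoxy]methyl acetate
Conditions: K2CO3, DMF, 0 °C → rt
Reagents that add atoms: none
Why: Williamson O-alkylation of the phenoxide at the highly reactive alpha-halo ether carbon, giving an acetoxymethyl ether that stores the O1–C2 oxocarbenium ion.

Step 7
Reactants: 9 2-{[2,3-bis(benzyloxy)-4-methoxy-5-(2-methylbut-3-en-2-yl)phenyl]methylidene}-1,3-dithiane; 12 [3-(benzyloxy)phenoxy]methyl acetate
Product: 14 rac-7-(benzyloxy)-3-[2,3-bis(benzyloxy)-4-methoxy-5-(2-methylbut-3-en-2-yl)phenyl]-2,3-dihydrospiro[chromene-4,2'-[1,3]dithiane], via dithienium triflate 13 (not isolated)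
Conditions: TMSOTf (1.2 equiv), 2,6-di-tert-butyl-4-methylpyridine (1.3 equiv), CH2Cl2, −78 °C → rt; aq. NaHCO3
Reagents that add atoms: none
Why: Proposed new method: TMSOTf ionises 12 to the aryloxymethyl cation (C2=O1+ on ring A), which is captured at the sulfur-free carbon of 9 to form C2–C3 and the 1,3-dithian-2-ylium ion 13; C4a of ring A then attacks the dithienium carbon to form C4–C4a, and proton loss to the hindered pyridine gives 14. The closest known reaction types are the oxa-Povarov reaction (cationic [4+2] of aryl oxocarbenium ions with alkenes to chromans) and the Friedel–Crafts cyclisation of dithienium ions generated from ketene dithioacetals; their combination with a formaldehyde-level oxocarbenium ion and a ketene surrogate is untested. Ring C closes in a 6-exo-trig Friedel–Crafts mode, the arene carbon adding to the exocyclic C=S+ bond. C3 is created in the first bond formation without control and is deliberately racemic, to be set in step 9; the spiro carbon C4 is not stereogenic. The step needs C-alkylation of 9 to outrun Friedel–Crafts self-alkylation of 12, which the much higher pi-nucleophilicity of the ketene dithioacetal should secure, and closure para instead of ortho to the 7-benzyloxy group, which the double activation of C4a (ortho to O1, para to O7) and sterics secure. The hindered base keeps 9 from being sequestered by TfOH, while its pyridinium triflate can still re-protonate any ketene dithioacetal formed from 13 by proton loss.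

Step 8
Reactants: 14 rac-7-(benzyloxy)-3-[2,3-bis(benzyloxy)-4-methoxy-5-(2-methylbut-3-en-2-yl)phenyl]-2,3-dihydrospiro[chromene-4,2'-[1,3]dithiane]
Product: 15 rac-7-(benzyloxy)-3-[2,3-bis(benzyloxy)-4-methoxy-5-(2-methylbut-3-en-2-yl)phenyl]-2,3-dihydro-4H-chromen-4-one
Conditions: MeI (excess), CaCO3, MeCN/H2O (9:1), 45 °C
Reagents that add atoms: water, O
Why: Alkylative dithioketal hydrolysis, in which S-methylation makes sulfur a leaving group, the para-benzyloxyaryl ring stabilises the thionium ion and water delivers the C4 carbonyl oxygen.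

Step 9
Reactants: 15 rac-7-(benzyloxy)-3-[2,3-bis(benzyloxy)-4-methoxy-5-(2-methylbut-3-en-2-yl)phenyl]-2,3-dihydro-4H-chromen-4-one
Product: 16 (3S,4S)-7-(benzyloxy)-3-[2,3-bis(benzyloxy)-4-methoxy-5-(2-methylbut-3-en-2-yl)phenyl]-3,4-dihydro-2H-chromen-4-ol (cis)
Conditions: RuCl(p-cymene)[(S,S)-TsDPEN] (3 mol %), HCO2H/Et3N, EtOAc, 40 °C
Reagents that add atoms: none
Why: Noyori–Ikariya asymmetric transfer hydrogenation with dynamic kinetic resolution, in which amine-mediated enolisation interconverts the C3 epimers while the (S,S) catalyst sets C4 as S (as for aryl ketones generally) and delivers hydride anti to the 3-aryl group, so the cis (3S,4S) alcohol should form and the isolated alkene is untouched.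

Step 10
Reactants: 16 (3S,4S)-7-(benzyloxy)-3-[2,3-bis(benzyloxy)-4-methoxy-5-(2-methylbut-3-en-2-yl)phenyl]-3,4-dihydro-2H-chromen-4-ol
Product: 17 (3S)-7-(benzyloxy)-3-[2,3-bis(benzyloxy)-4-methoxy-5-(2-methylbut-3-en-2-yl)phenyl]-2,3-dihydro-4H-chromen-4-one
Conditions: Dess–Martin periodinane, CH2Cl2, 0 °C → rt
Reagents that add atoms: none
Why: Dess–Martin oxidation under non-basic conditions returns the ketone without enolising C3, so the configuration set in step 9 is kept.

Step 11
Reactants: 17 (3S)-7-(benzyloxy)-3-[2,3-bis(benzyloxy)-4-methoxy-5-(2-methylbut-3-en-2-yl)phenyl]-2,3-dihydro-4H-chromen-4-one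
Product: 18 (3S)-3-[2,3-dihydroxy-4-methoxy-5-(2-methylbut-3-en-2-yl)phenyl]-7-hydroxy-2,3-dihydro-4H-chromen-4-one
Conditions: BCl3, pentamethylbenzene, CH2Cl2, −78 °C; MeOH/CHCl3 quench at −78 °C
Reagents that add atoms: none
Why: Lewis-acid debenzylation with a non-basic cation scavenger, which at −78 °C should cleave aryl benzyl ethers much faster than the aryl methyl ether, leave the monosubstituted alkene alone and, having no base present, not enolise C3.

**Compound list**

1 | 2,3,4-trihydroxybenzaldehyde | O=Cc1ccc(O)c(O)c1O | starting material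
2 | 1-bromo-3-methylbut-2-ene | CC(C)=CCBr | starting material
3 | 2,3-dihydroxy-4-[(3-methylbut-2-en-1-yl)oxy]benzaldehyde | O=Cc1ccc(OCC=C(C)C)c(O)c1O | intermediate
4 | 2,3-bis(benzyloxy)-4-[(3-methylbut-2-en-1-yl)oxy]benzaldehyde | O=Cc1ccc(OCC=C(C)C)c(OCc2ccccc2)c1OCc1ccccc1 | intermediate
5 | 2,3-bis(benzyloxy)-4-hydroxy-5-(2-methylbut-3-en-2-yl)benzaldehyde | O=Cc1cc(C(C)(C)C=C)c(O)c(OCc2ccccc2)c1OCc1ccccc1 | intermediate
6 | 2,3-bis(benzyloxy)-4-methoxy-5-(2-methylbut-3-en-2-yl)benzaldehyde | O=Cc1cc(C(C)(C)C=C)c(OC)c(OCc2ccccc2)c1OCc1ccccc1 | intermediate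
7 | 2-(trimethylsilyl)-1,3-dithiane | C[Si](C)(C)C1SCCCS1 | starting material
8 | 2-lithio-2-(trimethylsilyl)-1,3-dithiane | [Li]C1([Si](C)(C)C)SCCCS1 | intermediate
9 | 2-{[2,3-bis(benzyloxy)-4-methoxy-5-(2-methylbut-3-en-2-yl)phenyl]methylidene}-1,3-dithiane | C=CC(C)(C)c1cc(C=C2SCCCS2)c(OCc2ccccc2)c(OCc2ccccc2)c1OC | intermediate
10 | 3-(benzyloxy)phenol | Oc1cccc(OCc2ccccc2)c1 | starting material
11 | bromomethyl acetate | CC(=O)OCBr | starting material
12 | [3-(benzyloxy)phenoxy]methyl acetate | CC(=O)OCOc1cccc(OCc2ccccc2)c1 | intermediate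
13 | rac-2-{1-[2,3-bis(benzyloxy)-4-methoxy-5-(2-methylbut-3-en-2-yl)phenyl]-2-[3-(benzyloxy)phenoxy]ethyl}-1,3-dithian-2-ylium triflate | C=CC(C)(C)c1cc(C(COc2cccc(OCc3ccccc3)c2)C2=[S+]CCCS2)c(OCc2ccccc2)c(OCc2ccccc2)c1OC.[O-]S(=O)(=O)C(F)(F)F | intermediate
14 | rac-7-(benzyloxy)-3-[2,3-bis(benzyloxy)-4-methoxy-5-(2-methylbut-3-en-2-yl)phenyl]-2,3-dihydrospiro[chromene-4,2'-[1,3]dithiane] | C=CC(C)(C)c1cc(C2COc3cc(OCc4ccccc4)ccc3C23SCCCS3)c(OCc2ccccc2)c(OCc2ccccc2)c1OC | intermediate
15 | rac-7-(benzyloxy)-3-[2,3-bis(benzyloxy)-4-methoxy-5-(2-methylbut-3-en-2-yl)phenyl]-2,3-dihydro-4H-chromen-4-one | C=CC(C)(C)c1cc(C2COc3cc(OCc4ccccc4)ccc3C2=O)c(OCc2ccccc2)c(OCc2ccccc2)c1OC | intermediate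
16 | (3S,4S)-7-(benzyloxy)-3-[2,3-bis(benzyloxy)-4-methoxy-5-(2-methylbut-3-en-2-yl)phenyl]-3,4-dihydro-2H-chromen-4-ol | C=CC(C)(C)c1cc([C@H]2COc3cc(OCc4ccccc4)ccc3[C@H]2O)c(OCc2ccccc2)c(OCc2ccccc2)c1OC | intermediate
17 | (3S)-7-(benzyloxy)-3-[2,3-bis(benzyloxy)-4-methoxy-5-(2-methylbut-3-en-2-yl)phenyl]-2,3-dihydro-4H-chromen-4-one | C=CC(C)(C)c1cc([C@H]2COc3cc(OCc4ccccc4)ccc3C2=O)c(OCc2ccccc2)c(OCc2ccccc2)c1OC | intermediate
18 | (3S)-3-[2,3-dihydroxy-4-methoxy-5-(2-methylbut-3-en-2-yl)phenyl]-7-hydroxy-2,3-dihydro-4H-chromen-4-one | C=CC(C)(C)c1cc([C@H]2COc3cc(O)ccc3C2=O)c(O)c(O)c1OC | target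

**Count**

Total steps: 11. Longest linear sequence: 10 steps (steps 1–5 and 7–11; step 6 is the one-step side branch).

**Steps most likely to fail**

Step 7 (Proposed new method). What may go wrong: the aryloxymethyl cation may alkylate electron-rich arenes instead of the ketene dithioacetal. The dithienium ion may also be trapped by the neighbouring 2'-benzyloxy oxygen (five-membered closure with loss of benzyl), or stall as the deprotonated ketene dithioacetal instead of closing ring C. Fallback with known chemistry, setting out from 9 and coming back at 15, making the two bonds in separate steps: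
- 9 is solvolysed (HgCl2, aq. MeOH, reflux) to methyl [2,3-bis(benzyloxy)-4-methoxy-5-(2-methylbut-3-en-2-yl)phenyl]acetate F1.
- Base-catalysed hydroxymethylation (paraformaldehyde, cat. K2CO3, DMSO) should give the racemic methyl 3-hydroxy-2-arylpropanoate F2.
- Mitsunobu etherification with phenol 10 (PPh3, DIAD, THF) should give the racemic methyl 2-aryl-3-[3-(benzyloxy)phenoxy]propanoate F3.
- LiOH saponification gives the racemic 2-aryl-3-[3-(benzyloxy)phenoxy]propanoic acid F4.
- Intramolecular Friedel–Crafts acylation (trifluoroacetic anhydride, CH2Cl2) closes ring C to 15, bypassing 14.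

Step 3. What may go wrong: ionisation of the prenyl ether (loss of the prenyl group or a 1,3-shift to the linear prenyl isomer) and further thermal reorganisation of the ortho-(1,1-dimethylallyl)phenol at 180 °C. Fallback, setting out from 1 and coming back at 6, replacing the sigmatropic shift by a cross-coupling:
- 1 is methylated selectively at the 4-OH (MeI, Li2CO3, DMF) to 2,3-dihydroxy-4-methoxybenzaldehyde F5.
- Benzylation (BnBr, K2CO3, DMF) gives 2,3-bis(benzyloxy)-4-methoxybenzaldehyde F6.
- Bromination para to the 2-benzyloxy group (NBS, MeCN) gives 2,3-bis(benzyloxy)-5-bromo-4-methoxybenzaldehyde F7.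
- A gamma-selective (branched) Suzuki–Miyaura coupling with prenylboronic acid pinacol ester (Pd(OAc)2, a dialkylbiarylphosphine ligand chosen for branched selectivity, aq. K3PO4, THF, 40 °C) gives 6.

Step 11. What may go wrong: partial loss of the C3 configuration through Lewis-acid-promoted enolisation while three benzyl ethers are cleaved. Fallback, setting out from 15 and coming back at 18, moving the debenzylation ahead of the stereo-defining step:
- Racemic 15 is debenzylated (BCl3, pentamethylbenzene, CH2Cl2, −78 °C) to the racemic triol F8.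
- Silylation (TBSCl, imidazole, DMF) gives the racemic tris(tert-butyldimethylsilyl) ether F9.
- The transfer hydrogenation of step 9 should give the (3S,4S)-tris-silyl alcohol F10.
- Dess–Martin oxidation gives the (3S)-tris-silyl ketone F11.
- HF·pyridine (THF, 0 °C) frees 18 under mildly acidic conditions without a strong Lewis acid.

**Further compounds**

F1 | step 7 | methyl [2,3-bis(benzyloxy)-4-methoxy-5-(2-methylbut-3-en-2-yl)phenyl]acetate | C=CC(C)(C)c1cc(CC(=O)OC)c(OCc2ccccc2)c(OCc2ccccc2)c1OC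
F2 | step 7 | rac-methyl 2-[2,3-bis(benzyloxy)-4-methoxy-5-(2-methylbut-3-en-2-yl)phenyl]-3-hydroxypropanoate | C=CC(C)(C)c1cc(C(CO)C(=O)OC)c(OCc2ccccc2)c(OCc2ccccc2)c1OC
F3 | step 7 | rac-methyl 2-[2,3-bis(benzyloxy)-4-methoxy-5-(2-methylbut-3-en-2-yl)phenyl]-3-[3-(benzyloxy)phenoxy]propanoate | C=CC(C)(C)c1cc(C(COc2cccc(OCc3ccccc3)c2)C(=O)OC)c(OCc2ccccc2)c(OCc2ccccc2)c1OC
F4 | step 7 | rac-2-[2,3-bis(benzyloxy)-4-methoxy-5-(2-methylbut-3-en-2-yl)phenyl]-3-[3-(benzyloxy)phenoxy]propanoic acid | C=CC(C)(C)c1cc(C(COc2cccc(OCc3ccccc3)c2)C(=O)O)c(OCc2ccccc2)c(OCc2ccccc2)c1OC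
F5 | step 3 | 2,3-dihydroxy-4-methoxybenzaldehyde | COc1ccc(C=O)c(O)c1O
F6 | step 3 | 2,3-bis(benzyloxy)-4-methoxybenzaldehyde | COc1ccc(C=O)c(OCc2ccccc2)c1OCc1ccccc1
F7 | step 3 | 2,3-bis(benzyloxy)-5-bromo-4-methoxybenzaldehyde | COc1c(Br)cc(C=O)c(OCc2ccccc2)c1OCc1ccccc1
F8 | step 11 | rac-3-[2,3-dihydroxy-4-methoxy-5-(2-methylbut-3-en-2-yl)phenyl]-7-hydroxy-2,3-dihydro-4H-chromen-4-one | C=CC(C)(C)c1cc(C2COc3cc(O)ccc3C2=O)c(O)c(O)c1OC
F9 | step 11 | rac-7-[(tert-butyldimethylsilyl)oxy]-3-{2,3-bis[(tert-butyldimethylsilyl)oxy]-4-methoxy-5-(2-methylbut-3-en-2-yl)phenyl}-2,3-dihydro-4H-chromen-4-one | C=CC(C)(C)c1cc(C2COc3cc(O[Si](C)(C)C(C)(C)C)ccc3C2=O)c(O[Si](C)(C)C(C)(C)C)c(O[Si](C)(C)C(C)(C)C)c1OC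
F10 | step 11 | (3S,4S)-7-[(tert-butyldimethylsilyl)oxy]-3-{2,3-bis[(tert-butyldimethylsilyl)oxy]-4-methoxy-5-(2-methylbut-3-en-2-yl)phenyl}-3,4-dihydro-2H-chromen-4-ol | C=CC(C)(C)c1cc([C@H]2COc3cc(O[Si](C)(C)C(C)(C)C)ccc3[C@H]2O)c(O[Si](C)(C)C(C)(C)C)c(O[Si](C)(C)C(C)(C)C)c1OC
F11 | step 11 | (3S)-7-[(tert-butyldimethylsilyl)oxy]-3-{2,3-bis[(tert-butyldimethylsilyl)oxy]-4-methoxy-5-(2-methylbut-3-en-2-yl)phenyl}-2,3-dihydro-4H-chromen-4-one | C=CC(C)(C)c1cc([C@H]2COc3cc(O[Si](C)(C)C(C)(C)C)ccc3C2=O)c(O[Si](C)(C)C(C)(C)C)c(O[Si](C)(C)C(C)(C)C)c1OC
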